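**Plan**

- The target is the ester of 19-(furan-2-yl)nonadeca-5,7-diynoic acid with 11-(furan-2-yl)undeca-4,6-diyn-1-ol. It has no stereocentre and no stereogenic double bond, so no stereochemistry has to be set.
- The first cut is the C8(sp)–C9(sp3) bond of the acyl chain. C8 is the free end of the conjugated 5,7-diyne and can carry bromine. C9 is an unbranched primary CH2 heading ten further methylenes that end at C2 of a furan ring, so it can arise as an unstabilised primary radical from a carboxyl group one carbon further out (a furan-capped C12 fatty acid as its N-hydroxyphthalimide ester).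
- The next cuts are the ester C–O bond, the central sp–sp bond of each 1,3-diyne (Cadiot–Chodkiewicz, bromine always on the furan-free partner), and the furan–chain bonds (2-furyllithium alkylation; furfural Wittig).
- Forward order: alcohol arm (steps 1–4), bromodiyne acid (steps 5–6), esterification (step 7), fatty-acid arm and its activation (steps 8–10), then the decarboxylative sp3–sp coupling as the last step (step 11).
- The helpers are the bromine on C8, the extra carboxyl carbon with its phthalimide ester on C9, and the silyl cap of step 5. All are lost in or before the key step.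

Key step: step 11

Assumption: (10-carboxydecyl)triphenylphosphonium bromide and (bromoethynyl)triisopropylsilane are taken as catalogue compounds.

**Route**

Step 1
Reactants: 1 furan; 2 1,4-dibromobutane
Product: 4 2-(4-bromobutyl)furan, via 2-furyllithium 3 (not isolated)
Conditions: n-BuLi, THF, −78 → 0 °C; then added to 2 (3 equiv), THF, −78 °C → rt
Reagents that add atoms: none
Why: Furan is lithiated at C2 next to the ring oxygen and the 2-furyllithium should displace one bromide of the dibromide by SN2, with inverse addition into excess 2 suppressing double alkylation.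

Step 2
Reactants: 4 2-(4-bromobutyl)furan; 5 lithium acetylide–ethylenediamine complex
Product: 6 2-(hex-5-yn-1-yl)furan
Conditions: DMSO, 10 °C → rt
Reagents that add atoms: none
Why: SN2 alkylation of lithium acetylide on the unhindered primary bromide in DMSO should install the terminal alkyne, with elimination only a minor pathway.

Step 3
Reactants: 7 pent-4-yn-1-ol
Product: 8 5-bromopent-4-yn-1-ol
Conditions: NBS, AgNO3 (10 mol%), acetone, rt, dark
Reagents that add atoms: N-bromosuccinimide, O=C1CCC(=O)N1Br
Why: Silver-catalysed electrophilic bromination of the terminal alkyne C–H should give the 1-bromoalkyne with the free hydroxyl untouched; the bromine is placed on this furan-free partner because 2-alkylfurans are themselves brominated by NBS.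

Step 4
Reactants: 6 2-(hex-5-yn-1-yl)furan; 8 5-bromopent-4-yn-1-ol
Product: 9 11-(furan-2-yl)undeca-4,6-diyn-1-ol
Conditions: CuCl (10 mol%), NH2OH·HCl, 30% aq. n-BuNH2, Et2O, 0 °C → rt; 8 added slowly
Reagents that add atoms: none
Why: Cadiot–Chodkiewicz coupling, in which the copper acetylide of 6 (monovalent copper kept reduced by hydroxylamine) should couple with bromoalkyne 8 to the unsymmetrical 1,3-diyne, slow addition of 8 limiting its homocoupling.

Step 5
Reactants: 10 hex-5-ynoic acid; 11 (bromoethynyl)triisopropylsilane
Product: 12 8-(triisopropylsilyl)octa-5,7-diynoic acid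
Conditions: CuCl (10 mol%), NH2OH·HCl, 30% aq. n-BuNH2, THF, 0 °C → rt; then 1 M HCl to pH 3
Reagents that add atoms: none
Why: A second Cadiot–Chodkiewicz coupling should build the acyl-side diyne, the acid reacting as its butylammonium salt and the bulky silyl cap resisting cleavage by the amine.

Step 6
Reactants: 12 8-(triisopropylsilyl)octa-5,7-diynoic acid
Product: 13 8-bromoocta-5,7-diynoic acid
Conditions: NBS, AgF, MeCN, rt, dark
Reagents that add atoms: N-bromosuccinimide, O=C1CCC(=O)N1Br
Why: Desilylative bromination of a silyl-capped alkyne, in which silver fluoride should cleave the C–Si bond to a silver diynylide that NBS brominates at C8; it is run before the furan-bearing alcohol is attached so that no furan is exposed to NBS.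

Step 7
Reactants: 9 11-(furan-2-yl)undeca-4,6-diyn-1-ol; 13 8-bromoocta-5,7-diynoic acid
Product: 14 11-(furan-2-yl)undeca-4,6-diyn-1-yl 8-bromoocta-5,7-diynoate
Conditions: EDC·HCl, DMAP (10 mol%), CH2Cl2, 0 °C → rt, dark
Reagents that add atoms: none
Why: Steglich esterification under neutral carbodiimide activation should acylate the primary alcohol while leaving the bromodiyne, the internal diyne and the furan alone.

Step 8
Reactants: 15 furfural (furan-2-carbaldehyde); 16 (10-carboxydecyl)triphenylphosphonium bromide
Product: 18 12-(furan-2-yl)dodec-11-enoic acid (Z/E mixture, Z expected to predominate), via carboxylate ylide 17 (not isolated)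
Conditions: NaHMDS (2.2 equiv), THF, 0 °C; then 15, −78 °C → rt; 1 M HCl work-up
Reagents that add atoms: none
Why: Wittig olefination, in which two equivalents of base should give the carboxylate ylide that condenses with furfural to join the furan to the C12 acid chain; the alkene geometry is irrelevant because step 9 removes it.

Step 9
Reactants: 18 12-(furan-2-yl)dodec-11-enoic acid
Product: 19 12-(furan-2-yl)dodecanoic acid
Conditions: H2 (1 atm), 5% Pd/C, EtOAc, rt, stopped after one equivalent of H2
Reagents that add atoms: none
Why: Catalytic hydrogenation should saturate the conjugated disubstituted alkene well before the aromatic furan ring is attacked, which is why the uptake is limited to one equivalent.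

Step 10
Reactants: 19 12-(furan-2-yl)dodecanoic acid
Product: 20 1,3-dioxoisoindolin-2-yl 12-(furan-2-yl)dodecanoate
Conditions: N-hydroxyphthalimide, DIC, DMAP (10 mol%), CH2Cl2, rt
Reagents that add atoms: N-hydroxyphthalimide, ON1C(=O)c2ccccc2C1=O
Why: Carbodiimide condensation should give the redox-active N-hydroxyphthalimide ester that makes the carboxyl group a one-electron leaving group.

Step 11
Reactants: 14 11-(furan-2-yl)undeca-4,6-diyn-1-yl 8-bromoocta-5,7-diynoate; 20 1,3-dioxoisoindolin-2-yl 12-(furan-2-yl)dodecanoate
Product: 21 11-(furan-2-yl)undeca-4,6-diyn-1-yl 19-(furan-2-yl)nonadeca-5,7-diynoate (target)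
Conditions: NiBr2(dme) (10 mol%), 4,4'-di-tert-butyl-2,2'-bipyridine (10 mol%), Mn powder (2 equiv), LiBr (1 equiv), DMA, rt, argon, dark
Reagents that add atoms: none
Why: Manganese should reduce the NiBr2(dme)/bipyridine complex to zerovalent nickel, which inserts into the C(sp)–Br bond of 14 to give a diynylnickel bromide (divalent nickel); single-electron reduction of ester 20 then expels phthalimide anion and CO2 and releases the primary 11-(furan-2-yl)undecyl radical, which is captured at nickel and leaves by C(sp3)–C(sp) reductive elimination from trivalent nickel, forming the C8–C9 bond before manganese closes the cycle. The closest known reaction type is the nickel-catalysed reductive decarboxylative alkynylation of N-hydroxyphthalimide esters with 1-bromoalkynes (a cross-electrophile coupling), applied here to a 1-bromo-1,3-diyne and a primary fatty-acid ester. No ring is closed and no stereocentre is created. The step needs cross-coupling over homocoupling, which the two different activation modes should secure (two-electron oxidative addition for the sp C–Br bond, one-electron fragmentation for the ester), and it needs site selectivity for C8, which carries the only carbon–halogen bond in either partner. The unstabilised primary radical has no 5-exo or 6-exo acceptor within reach (the furan is ten methylenes away) and should be trapped by nickel faster than it adds to the furans or the internal diyne, while the carboxylic ester, both furan rings and the second diyne are inert to Mn and LiBr at room temperature.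

**Compound list**

1 | furan | c1ccoc1 | starting material
2 | 1,4-dibromobutane | BrCCCCBr | starting material
3 | 2-furyllithium | [Li]c1ccco1 | intermediate
4 | 2-(4-bromobutyl)furan | BrCCCCc1ccco1 | intermediate
5 | lithium acetylide–ethylenediamine complex | [Li]C#C.NCCN | starting material
6 | 2-(hex-5-yn-1-yl)furan | C#CCCCCc1ccco1 | intermediate
7 | pent-4-yn-1-ol | OCCCC#C | starting material
8 | 5-bromopent-4-yn-1-ol | OCCCC#CBr | intermediate
9 | 11-(furan-2-yl)undeca-4,6-diyn-1-ol | OCCCC#CC#CCCCCc1ccco1 | intermediate
10 | hex-5-ynoic acid | OC(=O)CCCC#C | starting material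
11 | (bromoethynyl)triisopropylsilane | BrC#C[Si](C(C)C)(C(C)C)C(C)C | starting material
12 | 8-(triisopropylsilyl)octa-5,7-diynoic acid | OC(=O)CCCC#CC#C[Si](C(C)C)(C(C)C)C(C)C | intermediate
13 | 8-bromoocta-5,7-diynoic acid | OC(=O)CCCC#CC#CBr | intermediate
14 | 11-(furan-2-yl)undeca-4,6-diyn-1-yl 8-bromoocta-5,7-diynoate | O=C(CCCC#CC#CBr)OCCCC#CC#CCCCCc1ccco1 | intermediate
15 | furfural (furan-2-carbaldehyde) | O=Cc1ccco1 | starting material
16 | (10-carboxydecyl)triphenylphosphonium bromide | OC(=O)CCCCCCCCCC[P+](c1ccccc1)(c1ccccc1)c1ccccc1.[Br-] | starting material
17 | sodium 11-(triphenyl-λ5-phosphanylidene)undecanoate (carboxylate ylide) | [Na+].[O-]C(=O)CCCCCCCCCC=P(c1ccccc1)(c1ccccc1)c1ccccc1 | intermediate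
18 | 12-(furan-2-yl)dodec-11-enoic acid (Z/E mixture; Z isomer drawn) | OC(=O)CCCCCCCCC/C=C\c1ccco1 | intermediate
19 | 12-(furan-2-yl)dodecanoic acid | OC(=O)CCCCCCCCCCCc1ccco1 | intermediate
20 | 1,3-dioxoisoindolin-2-yl 12-(furan-2-yl)dodecanoate | O=C(CCCCCCCCCCCc1ccco1)ON1C(=O)c2ccccc2C1=O | intermediate
21 | 11-(furan-2-yl)undeca-4,6-diyn-1-yl 19-(furan-2-yl)nonadeca-5,7-diynoate | O=C(CCCC#CC#CCCCCCCCCCCCc1ccco1)OCCCC#CC#CCCCCc1ccco1 | target

**Count and risks**

Total step count: 11. Longest linear sequence: 5 steps (1 → 2 → 4 → 7 → 11).

Steps most likely to fail:

Step 11. Reductive homocoupling or hydrodebromination of the bromodiyne at nickel may outrun radical capture, and the phthalimide ester may be reduced too early so that the alkyl radical dimerises or is quenched. The fallback makes the same C8–C9 bond by a two-electron palladium/copper alkyl Sonogashira coupling instead of a radical cross-electrophile coupling. It sets out from 9 and 12: Steglich esterification (EDC·HCl, DMAP, CH2Cl2) should give 11-(furan-2-yl)undeca-4,6-diyn-1-yl 8-(triisopropylsilyl)octa-5,7-diynoate F1, and TBAF buffered with AcOH (THF, 0 °C) should free the terminal diyne ester 11-(furan-2-yl)undeca-4,6-diyn-1-yl octa-5,7-diynoate F2. In parallel, 2-furyllithium 3 (from 1) is alkylated with excess 1,11-dibromoundecane to 2-(11-bromoundecyl)furan F3. Coupling of F2 with F3 under [(π-allyl)PdCl]2, 1,3-bis(1-adamantyl)imidazolium chloride, CuI and Cs2CO3 in DMF/Et2O at 45 °C should come back to the route at 21.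

Step 6. Cleavage of the hindered silicon–carbon bond may stall if the free carboxylic acid ties up silver or fluoride, and the bromodiyne may polymerise on concentration or in light. The fallback reverses the polarity of the diyne construction and uses a labile silyl group that is exchanged for bromine without fluoride. It sets out from 10: NBS with catalytic AgNO3 in acetone should give 6-bromohex-5-ynoic acid F4. Cadiot–Chodkiewicz coupling of F4 with ethynyltrimethylsilane (CuCl, NH2OH·HCl, aq. n-BuNH2, 0 °C, short contact) should give 8-(trimethylsilyl)octa-5,7-diynoic acid F5. Silver-catalysed bromodesilylation of F5 (NBS, AgNO3 cat., acetone, dark) should come back to the route at 13.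

Step 7. The bromodiyne acid may decompose during carbodiimide activation, either by rearrangement of the activated acid to an N-acylurea or by nucleophilic attack of DMAP on the bromoalkyne. The fallback forms the ester by O-alkylation of the carboxylate instead of acyl activation. It sets out from 9: MsCl and Et3N in CH2Cl2 at 0 °C should give 11-(furan-2-yl)undeca-4,6-diyn-1-yl methanesulfonate F6. SN2 displacement of F6 by the caesium salt of 13 (Cs2CO3, DMF, rt, dark) should come back to the route at 14.

**Further compounds**

F1 | step 11 | 11-(furan-2-yl)undeca-4,6-diyn-1-yl 8-(triisopropylsilyl)octa-5,7-diynoate | O=C(CCCC#CC#C[Si](C(C)C)(C(C)C)C(C)C)OCCCC#CC#CCCCCc1ccco1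
F2 | step 11 | 11-(furan-2-yl)undeca-4,6-diyn-1-yl octa-5,7-diynoate | O=C(CCCC#CC#C)OCCCC#CC#CCCCCc1ccco1
F3 | step 11 | 2-(11-bromoundecyl)furan | BrCCCCCCCCCCCc1ccco1
F4 | step 6 | 6-bromohex-5-ynoic acid | OC(=O)CCCC#CBr
F5 | step 6 | 8-(trimethylsilyl)octa-5,7-diynoic acid | OC(=O)CCCC#CC#C[Si](C)(C)C
F6 | step 7 | 11-(furan-2-yl)undeca-4,6-diyn-1-yl methanesulfonate | CS(=O)(=O)OCCCC#CC#CCCCCc1ccco1
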